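I counted ligand, not hours.

| setting | south-west | east | midnight | dusk | summer | spring |
|---|---|---|---|---|---|---|
| starting complex | 0.076 M | 0.076 M | 0.076 M | 0.076 M | 0.076 M (fed, over 24.0 h) | 0.076 M |
| incoming ligand | 2 equiv | 1 equiv | 2.00 equiv (fed, over 24.0 h) | 2.00 equiv | 2.00 equiv | 2.00 equiv |
| leaving ligand | 1 equiv | 1 equiv | 1.00 equiv | 1.00 equiv | 1.00 equiv | 1.00 equiv |
| remark | run made earlier | run made earlier | a stirred flask in which incoming ligand is dosed at a steady rate over 24.0 h without added volume, worked up at 30 h | a single well-mixed tank run continuously and read at steady state, 30 h in it on average | a stirred flask in which starting complex is dosed at a steady rate over 24.0 h without added volume, worked up at 30 h | a closed flask charged with all of it at once and left for 30 h |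
| time |  |  | 30 h |  | 30 h | 30 h |

| run | time / h | complex with three exchanged / % | starting complex / % |
|---|---|---|---|
| south-west | 6.00 | 50 | 22 |
| south-west | 12.0 | 49 | 21 |
| south-west | 20.0 | 51 | 21 |
| south-west | 25.0 | 47 | 21 |
| south-west | 30.0 | 51 | 17 |
| east | 0.667 | 3 | 72 |
| east | 1.33 | 10 | 62 |
| east | 2.00 | 11 | 56 |
| east | 2.50 | 12 | 51 |
| east | 3.00 | 13 | 54 |

(standard deviation of a reading: 1.5 percentage points)

- the set-up with the highest amount of complex with three exchanged at the outlet or at the end, in percent of the starting complex put in ("none" if the first two lie within 2 percentage points) (midnight / dusk / summer / spring / none)
- amount of complex with three exchanged at the outlet or at the end, in percent of the starting complex put in, midnight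
- amount of complex with three exchanged at the outlet or at the end, in percent of the starting complex put in, dusk
- amount of complex with three exchanged at the outlet or at the end, in percent of the starting complex put in, summer
- amount of complex with three exchanged at the outlet or at the end, in percent of the starting complex put in, spring

- the stated concentrations are those of everything mixed, before any reaction; amounts are the same in each set-up
- the earlier runs were read with a standard deviation of 1.5 percentage points
- the feed brings no volume worth counting
- the earlier runs were made in a closed, stirred flask

South-west sat flat from its first reading, at a mean of 49.6 % complex with three exchanged and 20.4 % starting complex. If the unseen remainder holds at least one new ligand per complex, at least 1.79 equiv of the 2 equiv charged had gone, so I read the plateau as exhaustion of the limiting reagent, not as equilibrium.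

I therefore used the ligand yield E, the share of charged ligand sitting on the complex with three exchanged. While ligand is taken up, E is the rate of product formation, times 3, divided by the rate of ligand loss and summed over the run, so time drops out of that ratio. This rested on my assumption that product is not lost without ligand, which the south-west readings, between 47 % and 51 % with a scatter of 1.5 percentage points, could not test closely. South-west reads E = 74.4 %, and east, from its last 3 readings of 12.0 %, reads 36.0 %.

Spring repeats the south-west recipe, so I put it at 49.6 %. If every step is first order in ligand, the ligand concentration cancels from the ratio, so midnight gets the same value. For the dusk tank I had no better argument and took that value too.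

In east, starting complex had a half-life near 1.41 h (pseudo-first-order, a reading), far shorter than the 24.0 h feed of summer. Complex fed there meets ligand in excess, and E = 1 would give a ceiling of 66.7 %.

That E was the weak link. I kept the first half of the feed clean, which leaves 0.5 equiv of ligand for 0.5 of complex still to come. That is the east ratio, so the tail yields 12.0 % of its own complex, and summer comes to 56.0 %, or E = 84.0 %.

The forecast named summer, with 50 % for midnight, 49 % for dusk, 60 % for summer and 50 % for spring, because “Dosing the complex into excess ligand drives early portions fully to product and leaves late portions unreacted”; its summer stood above my 56.0 %.

The flasks gave 49.1 % in midnight, 48.3 % in dusk, 57.3 % in summer and 47.7 % in spring, so summer came first.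

    complex with one exchanged + incoming ligand → leaving ligand + complex with two exchanged (k = 36.9 /M/h)
    complex with two exchanged + incoming ligand → leaving ligand + complex with three exchanged (k = 15.2 /M/h)
    starting complex + complex with three exchanged → side product (k = 0.166 /M/h)
    starting complex + incoming ligand → leaving ligand + complex with one exchanged (k = 7.58 /M/h)

In summer the exchange steps ran through the 24.0 h feed, and at 30 h the flask held 57.3 % complex with three exchanged, 25.4 % starting complex, 4.63 % complex with one exchanged and 7.63 % complex with two exchanged, which is E = 85.9 %, 12 points above the south-west reading of 74.4 %. In midnight the same count gave E = 73.7 %, level with that reading, with 20.7 % starting complex and 19.4 % complex with two exchanged at the end.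

The runs are calculated with constants of no real substance, and the scatter is random.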